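The numbers in the tables are calculated for an exercise; scatter was added.

0.367 turnovers: that is what the ash run did to its substrate by 2.50 min, one turnover being one factor of e between substrate charged and substrate left.

| flask | substrate | reagent in the second phase | remark | time | volume of the second phase over the first |
|---|---|---|---|---|---|
| ash | 0.031 M | 0.056 M | run made earlier |  |  |
| cedar | 0.031 M | 0.089 M | run made earlier |  |  |
| elm | 0.062 M | 0.0403 M | run made earlier |  |  |
| flask | 0.031 M | 0.0403 M |  | 2.5 min | 0.25 |

- ash (time / min: target / %, substrate / %): 0.167: 0, 99.9; 0.417: 2.4, 97.3; 0.667: 4.6, 95.3; 1.00: 7.9, 90.6; 1.50: 11.5, 82.8; 2.00: 13.6, 76.9; 2.50: 15.8, 69.3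
- cedar (time / min: target / %, substrate / %): 0.333: 2.0, 97.4; 0.667: 5.7, 92.8; 1.00: 10.8, 85.7; 1.33: 14.2, 77.7; 2.00: 21.3, 64.0; 2.50: 23.2, 56.8
- elm (time / min: target / %, substrate / %): 0.200: 0, 99.2; 0.417: 1.1, 97.6; 0.667: 1.9, 96.6; 1.33: 4.7, 89.8; 2.50: 5.8, 81.1

(each reading ± 0.5 percentage points)

- amounts and yields of target count product in the second phase too
- in the second phase: reagent in the second phase, product in the second phase; everything else is in the first
- charges count per volume of the first phase; a concentration in a rate is the amount of a species over the volume of its own phase; every rate counts per litre of the first phase
- the numbers in the tables scatter by 0.5 percentage points (one standard deviation)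
- the earlier runs hold the two phases in the same ratio of volumes as the flask asked about

* the target and product in the second phase together standing at 2.5 min, as a percentage of the substrate charged
* part of the substrate charged that has reacted at 2.5 min

The cedar run, with 0.089 M of reagent in the second phase against the 0.056 M of ash, made 0.566 turnovers in the same time. So at this one substrate charge and this one time, the count nearly keeps step with the reagent charge: the two ratios are 1.54 and 1.59. But the elm run, with the flask's reagent and twice the substrate, counted 0.209, so I leave elm out of the scaling and use the two runs that share the flask's substrate.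

Scaling ash and cedar to 0.0403 M gives the turnover count of the flask, 0.260, so I expect 22.9 % of the substrate to have reacted. The ash run stood at 0.263 turnovers at 2.00 min, with 13.6 % target. The elm run, at its 0.209, held 5.8 %, so I put the flask's target somewhat below the ash reading.

The forecast says 22.5 % reacted and 12.5 % target, noting that “ash and cedar fall on one curve”.

The flask gives 22.8 % reacted and 11.5 % target and product in the second phase together. At 0.864 min, the step from substrate + reagent in the reaction phase to target uses substrate 7.2 times as fast as the step from substrate + target to side product. Read back, 22.8 % reacted is 0.259 turnovers, against the 0.260 I counted.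

    reagent in the reaction phase ⇌ reagent in the second phase, rate k1*([reagent in the reaction phase] - [reagent in the second phase]/K1) per volume of the first phase (partition coefficient = 23.4, kL = 0.0203 s⁻¹)
    substrate + reagent in the reaction phase → target (k = 0.495 M⁻¹ s⁻¹)
    target ⇌ product in the second phase, rate k3*([target] - [product in the second phase]/K3) per volume of the first phase (partition coefficient = 0.790, kL = 0.0165 s⁻¹)
    target → decomposed product (k = 0.00252 s⁻¹)
    substrate + target → side product (k = 0.184 M⁻¹ s⁻¹)
    target ⇌ isomer of the product (K = 0.792, k = 0.00263 s⁻¹)

Now read the same flask at 10 min: scaled with time, the count becomes 1.04 turnovers, so 64.7 % reacted. The computed flask has 71.4 % reacted.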